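Late times are where the growth of target can be read, so we start there.

| flask | substrate | reagent | temperature | remark | time |
|---|---|---|---|---|---|
| grey | 0.050 M | 0.050 M | 105 °C | run made earlier |  |
| green | 0.050 M | 0.034 M | 116 °C | run made earlier |  |
| blue | 0.050 M | 0.075 M | 105 °C | run made earlier |  |
| Friday's | 0.050 M (fed, over 6.0 min) | 0.0500 M |  | the addition at 70 °C, then warmed to 110 °C; the feed brings no volume worth counting | 8.0 min |
| Thursday's | 0.050 M (fed, over 6.0 min) | 0.0500 M | 110 °C | all else is in the flask from the start; the feed brings no volume worth counting | 8.0 min |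
| Tuesday's | 0.050 M (fed, over 40 s) | 0.0500 M | 110 °C | all else is in the flask from the start; the feed brings no volume worth counting | 8.0 min |
| Sunday's | 0.050 M | 0.0500 M (fed, over 6.0 min) | 110 °C | all else is in the flask from the start; the feed brings no volume worth counting | 8.0 min |

| run | time / min | target / % | substrate / % |
|---|---|---|---|
| grey | 0.667 | 0 | 98.1 |
| grey | 1.33 | 0.6 | 100.4 |
| grey | 2.00 | 0 | 100.3 |
| grey | 3.00 | 1.4 | 99.8 |
| grey | 4.00 | 1.8 | 96.7 |
| grey | 5.00 | 1.3 | 95.6 |
| green | 1.00 | 0 | 99.4 |
| green | 2.50 | 0.6 | 101.0 |
| green | 3.00 | 0 | 97.6 |
| green | 5.00 | 2.2 | 93.6 |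
| green | 6.00 | 6.8 | 90.2 |
| green | 8.00 | 9.5 | 79.2 |
| blue | 0.417 | 0 | 99.4 |
| blue | 1.33 | 0.4 | 101.1 |
| blue | 2.50 | 1.0 | 96.7 |
| blue | 3.00 | 1.2 | 96.4 |
| blue | 5.00 | 10.9 | 82.5 |
| blue | 6.00 | 17.5 | 68.0 |
| blue | 8.00 | 43.9 | 33.6 |

(each reading ± 1 percentage point)

- the best flask by amount of target, in percent of the substrate charged; "all alike" if 1.5 percentage points covers them all (Friday's / Thursday's / Tuesday's / Sunday's / all alike)
- amount of target at the end, in percent of the substrate charged, Friday's
- amount of target at the end, in percent of the substrate charged, Thursday's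
- amount of target at the end, in percent of the substrate charged, Tuesday's
- amount of target at the end, in percent of the substrate charged, Sunday's

- a reading or a percentage of target counts all its forms, free or not
- a reading of substrate is of its free form alone

The blue run climbs from 17.5% at 6.00 min to 43.9% at 8.00 min, which reads as a growth rate of 0.460 /min. Target that speeds its own making is autocatalysis. The green run, from 2.2% at 5.00 min to 9.5% at 8.00 min, reads 0.488 /min. Blue is colder with more reagent and green hotter with less, so for 110 °C and 0.0500 M we take their mean, 0.474 /min. That gives the doubling time of target, 1.46 min.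

What counts, then, is hot time divided by this doubling time. But the grey run at 105 °C reads 1.3% at 5.00 min, and Friday's addition stands colder, at 70 °C, so we count nothing from it. Friday's therefore has 2.00 min, or 1.37 doublings. Tuesday's, counting half its feed, has 7.67 min, or 5.24 doublings, more than Friday's. Target grown from a steady trickle follows the exponential of growth rate times hot time, less its starting value, so we expect Tuesday's to beat Friday's by a factor of 23.3. Thursday's and Sunday's, fed while hot, should lie between.

The forecast named Friday's, with 14% for Friday's, 4.5% for Thursday's, 12.5% for Tuesday's and 3% for Sunday's, on the ground “no reaction at 70 °C, so a full batch”.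

The flasks give 0.820% for Friday's, 5.81% for Thursday's, 17.2% for Tuesday's and 4.89% for Sunday's, so Tuesday's is best, by a factor of 21.0 over Friday's.

    substrate + reagent + target → 2 target (k = 890 /M²/min, Ea = 47.0 kJ/mol)
    substrate + reagent → target (k = 0.0420 /M/min, Ea = 99.0 kJ/mol)
    substrate + target ⇌ idle adduct, settled at all times (K = 52.0 /M, ΔH = 18.0 kJ/mol)
    target ⇌ isomer of the product (K = 3.80, k = 0.260 /min, Ea = 107 kJ/mol, ΔH = −24.0 kJ/mol)
    (constants at 110 °C)

On Tuesday's flask our 1.46 min allows 2.73 doublings over the second half of the time, a factor of 6.65, and target there goes from 2.39% to 17.2%. The largest single effect holding Tuesday's flask down, though not the whole of what does, is the tying up of substrate and target as idle adduct. With that tying up taken away, Tuesday's ends at 37.5% rather than 17.2%.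

The readings stem from a simulated flask with constants of no real substance; the scatter is artificial.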